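The plan rests on ring C: a tetrahydrofuran (O, C9, C11, C12, C13) whose two fully substituted α-carbons hold C8 and C14 on the same face. Cutting C9–C11 and C12–C13 leads back to a 3-oxidopyrylium and methyl acrylate. Their [5+2] cycloaddition forms both bonds at once, closes ring C inside an 8-oxabicyclo[3.2.1]octenone and sets C9 and C13 relative to C10. The C8–C7=C14 bridge that enforces the cis relationship is later cleaved to feed rings B and D. The precursor is a 6-acetoxypyran-3-one carrying CH2OTBS at C13 and, at C9, the enantioenriched 1,3,3-trimethyl-2-oxocyclohexyl group (ring A, quaternary C10).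

Key step: step 9

Assumption: atoms carry labdane numbers; read literally, the target SMILES has H-5 cis to the C-20 methyl (5β-H, cis A/B fusion) together with 7β-OH, 8α-OAc/8β-CH3, 9α-O and 13S, so the route is built for exactly this isomer, and its epimerisable C5 is set late and kept away from base.

Step 1
Reactants: 1 2,2,6-trimethylcyclohexanone (racemic)
Product: 3 allyl 2,6,6-trimethylcyclohex-1-en-1-yl carbonate, via lithium enolate 2 (not isolated)
Conditions: LiN(SiMe3)2, THF, 0 °C; allyl chloroformate, −78 °C to rt
Reagents that add atoms: allyl chloroformate, C=CCOC(=O)Cl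
Why: The ketone has only one enolisable position, so deprotonation gives a single tetrasubstituted enolate, which the hard chloroformate acylates on oxygen (enolate O-acylation).

Step 2
Reactants: 3 allyl enol carbonate
Product: 4 (R)-2-allyl-2,6,6-trimethylcyclohexanone
Conditions: Pd2(dba)3 (2.5 mol %), (R)-t-BuPHOX [(R)-4-tert-butyl-2-(2-diphenylphosphinophenyl)-4,5-dihydrooxazole] (6 mol %), THF, 25 °C
Reagents that add atoms: none
Why: In this decarboxylative asymmetric allylic alkylation (Tsuji–Trost type), loss of CO2 gives a π-allylpalladium enolate that recombines at carbon inside the chiral ligand sphere to create quaternary C10; the (R)-ligand is chosen because the (S)-ligand gives (S)-2-allyl-2-alkylcyclohexanones, and this enol carbonate is a standard substrate of the method.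

Step 3
Reactants: 4 (R)-allyl ketone
Product: 5 (R)-2,2,6-trimethyl-6-[(E)-prop-1-enyl]cyclohexanone
Conditions: RuHCl(CO)(PPh3)3 (5 mol %), toluene, 110 °C
Reagents that add atoms: none
Why: Ruthenium-hydride alkene isomerisation (insertion/β-hydride elimination) moves the terminal double bond one position to the more stable E-alkene and must stop there because C10 is quaternary, which also protects the stereocentre.

Step 4
Reactants: 5 (R)-propenyl ketone
Product: 6 (R)-1,3,3-trimethyl-2-oxocyclohexane-1-carbaldehyde
Conditions: O3, CH2Cl2, −78 °C; PPh3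
Reagents that add atoms: ozone, [O-][O+]=O
Why: Ozonolysis with reductive work-up cleaves the only alkene to the aldehyde carbon that becomes C9; the β-keto aldehyde has no α-hydrogen, so C10 cannot epimerise, and the neutral aprotic work-up avoids deformylation.

Step 5
Reactants: 7 furfuryl alcohol
Product: 8 tert-butyl(furan-2-ylmethoxy)dimethylsilane
Conditions: TBSCl, imidazole, CH2Cl2, rt
Reagents that add atoms: tert-butyldimethylsilyl chloride, CC(C)(C)[Si](C)(C)Cl
Why: Imidazole-promoted silylation of a primary alcohol protects the future O16 through all organometallic and oxidative steps.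

Step 6
Reactants: 8 silyl furfuryl ether; 6 (R)-keto aldehyde
Product: 10 (R)-2-[(S)-hydroxy{5-[(tert-butyldimethylsilyloxy)methyl]furan-2-yl}methyl]-2,6,6-trimethylcyclohexanone (C9 epimers carried together; S drawn), via 5-lithiofuran 9 (not isolated)
Conditions: n-BuLi, THF, −78 to 0 °C; 6, −78 °C; AcOH, −78 °C
Reagents that add atoms: none
Why: α-Lithiation of the furan at its free C5 position is followed by 1,2-addition to the aldehyde, which is far more reactive than the ketone buried between two quaternary carbons; the cold acidic quench forestalls retro-aldol cleavage, and the new carbinol centre C9 is planarised again in step 9.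

Step 7
Reactants: 10 furyl carbinol
Product: 11 6-hydroxy-6-[(tert-butyldimethylsilyloxy)methyl]-2-[(R)-1,3,3-trimethyl-2-oxocyclohexyl]-2H-pyran-3(6H)-one (epimers at C9 and C13; 2S,6R drawn)
Conditions: mCPBA, CH2Cl2, 0 °C
Reagents that add atoms: mCPBA, O=C(OO)c1cccc(Cl)c1
Why: In the Achmatowicz rearrangement, peracid oxidation opens the 2,5-disubstituted furan to the cis-enedione, which the C9 hydroxyl recloses as the six-membered hemiketal; C9 keeps its configuration and C13 forms as an anomeric mixture, both being erased in step 9.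

Step 8
Reactants: 11 hydroxypyranone
Product: 12 6-acetoxy-6-[(tert-butyldimethylsilyloxy)methyl]-2-[(R)-1,3,3-trimethyl-2-oxocyclohexyl]-2H-pyran-3(6H)-one (either epimer at C9 and C13 serves; 2S,6S drawn)
Conditions: Ac2O, pyridine, DMAP (cat.), CH2Cl2, 0 °C
Reagents that add atoms: acetic anhydride, CC(=O)OC(C)=O
Why: DMAP-catalysed acylation of the anomeric hydroxyl installs the leaving group for ylide formation, and only weak bases are present, so the ylide is not released prematurely.

Step 9
Reactants: 12 acetoxypyranone; 13 methyl acrylate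
Product: 15 methyl (1S,5R,6S)-5-[(tert-butyldimethylsilyloxy)methyl]-2-oxo-1-[(R)-1,3,3-trimethyl-2-oxocyclohexyl]-8-oxabicyclo[3.2.1]oct-3-ene-6-carboxylate (bridgeheads C9 and C13; exo ester at C12 drawn), via oxidopyrylium ylide 14 (not isolated)
Conditions: Et3N (3 equiv), methyl acrylate (20 equiv), MeCN, 70 °C, sealed tube
Reagents that add atoms: none
Why: Et3N removes H-9 and acetate leaves C13, releasing the planar 3-oxidopyrylium 14, a five-atom carbonyl-ylide-type dipole that adds suprafacially across C9 and C13 to the acrylate in a concerted but asynchronous [5+2] cycloaddition. This is the established base-induced oxidopyrylium–alkene cycloaddition of Achmatowicz-derived acetoxypyranones with acrylates, here with both termini substituted. Both rings close by intermolecular annulation in the same event: ring C (O, C9, C11, C12, C13) through the new bonds C9–C11 and C13–C12 on either side of the pyrylium oxygen, and the sacrificial cycloheptenone (C9, C8, C7, C14, C13, C12, C11) through the same two bonds. Regiochemistry follows ylide polarity, since the oxide at C8 makes C9 the nucleophilic terminus that bonds to the acrylate β-carbon, which places the ester on C12 next to C13. C9 and C13 are locked to each other because C7 ties C8 and C14 to one face of ring C, while their sense relative to C10 comes from a staggered transition state in which the bulky C5/C4 flank of ring A lies anti to the incoming alkene, the small C20 methyl sits next to the C8 oxide and C1 next to the ring oxygen, so that C11 bonds to the face of C9 opposite C5. C12 forms as an inconsequential exo/endo mixture (erased in step 11), and capture of the ylide before it dimerises is secured by the excess acrylate and by the two terminal substituents, which slow dimerisation.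

Step 10
Reactants: 15 cycloadduct
Product: 17 the corresponding C12 carboxylic acid, via trimethylstannyl ester 16 (not isolated)
Conditions: Me3SnOH, ClCH2CH2Cl, 80 °C; dilute aq HCl wash
Reagents that add atoms: trimethyltin hydroxide, C[Sn](C)(C)O
Why: Trimethyltin hydroxide ester hydrolysis (acyl substitution near neutrality) frees the acid without forming the C12 ester enolate, whose β-elimination would open the oxygen bridge, and without adding hydroxide to the enone.

Step 11
Reactants: 17 acid
Product: 19 (1S,5S)-5-[(tert-butyldimethylsilyloxy)methyl]-1-[(R)-1,3,3-trimethyl-2-oxocyclohexyl]-8-oxabicyclo[3.2.1]oct-3-en-2-one, via thiohydroxamate ester 18 (not isolated)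
Conditions: 1-hydroxypyridine-2(1H)-thione, DCC, DMAP (cat.), CH2Cl2, 0 °C, dark; t-BuSH, hν (tungsten lamp), rt
Reagents that add atoms: none
Why: In the Barton decarboxylation, carbodiimide coupling gives the thiohydroxamate, whose photolysis releases CO2 and a secondary C12 radical that abstracts hydrogen from the thiol, turning C12 into the required methylene and deleting its stereocentre.

Step 12
Reactants: 19 enone
Product: 20 the 3-iodo enone (iodine on C7; bridgeheads unchanged)
Conditions: I2, pyridine–CH2Cl2 (1:1), rt
Reagents that add atoms: iodine, II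
Why: α-Iodination of a cyclic enone proceeds by the pyridine/iodine addition–elimination sequence (Baylis–Hillman-type addition of pyridine at C14, iodination at C7, loss of pyridinium), which tolerates a quaternary γ-carbon as in 4,4-dialkylcyclohexenones.

Step 13
Reactants: 20 iodo enone
Product: 21 the 3-methyl enone (C6 as methyl on C7; bridgeheads unchanged)
Conditions: Me4Sn, PdCl2(PhCN)2 (5 mol %), AsPh3, CuI (10 mol %), NMP, 80 °C
Reagents that add atoms: tetramethylstannane, C[Sn](C)(C)C
Why: Stille coupling of the α-iodoenone installs C6 on C7, so that later cleavage of C7=C14 gives a methyl ketone at one end and an aldehyde at the other and the two termini need no further differentiation.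

Step 14
Reactants: 21 methyl enone
Product: 22 (1S,2R,5S)-5-[(tert-butyldimethylsilyloxy)methyl]-2,3-dimethyl-1-[(R)-1,3,3-trimethyl-2-oxocyclohexyl]-8-oxabicyclo[3.2.1]oct-3-en-2-ol
Conditions: MeLi, Et2O–THF, −78 °C; aq NH4Cl
Reagents that add atoms: methyllithium, [Li]C
Why: 1,2-Addition of methyllithium to the non-enolisable enone outruns attack on the C5 ketone flanked by two quaternary carbons, and the nucleophile enters C8 from the face next to the oxygen bridge and away from the C11–C12 bridge, so C17 ends anti to C11 and O8 anti to the ring oxygen (8β-methyl, 8α-oxygen).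

Step 15
Reactants: 22 tertiary allylic alcohol
Product: 24 keto lactol (3,8-dioxabicyclo[3.2.1]octane: O8 closed on C14; acetyl and methyl on C8; anomer mixture), via hydroxy keto aldehyde 23 (not isolated)
Conditions: O3, CH2Cl2, −78 °C; PPh3
Reagents that add atoms: ozone, [O-][O+]=O
Why: Ozonolysis with reductive work-up cuts the only alkene and with it the sacrificial seven-membered ring, leaving the methyl ketone C7(=O)–C6H3 on C8 and the aldehyde C14 on C13; because C8 and C14 are cis on ring C, the tertiary hydroxyl closes onto the aldehyde as a six-membered lactol.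

Step 16
Reactants: 24 keto lactol
Product: 25 alkynyl hydroxy diketone (ring C carrying at C9 ring A and C8(OH)(CH3)–C7(=O)–C6H3 and at C13 ethynyl and CH2OTBS)
Conditions: dimethyl (1-diazo-2-oxopropyl)phosphonate, K2CO3, MeOH, 0 °C to rt
Reagents that add atoms: dimethyl (1-diazo-2-oxopropyl)phosphonate, COP(=O)(OC)C(=[N+]=[N-])C(C)=O
Why: The Ohira–Bestmann (Seyferth–Gilbert) homologation acts on the aldehyde tautomer of the lactol and adds C15 as the alkyne terminus, ketones are inert under these mild carbonate conditions, and quaternary C13 cannot epimerise.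

Step 17
Reactants: 25 alkynyl hydroxy diketone
Product: 27 8α-hydroxy-16-(tert-butyldimethylsilyloxy)-9α,13-epoxylabd-5-en-14-yn-7-one (13S), via aldol ketol 26 (not isolated)
Conditions: KOt-Bu, t-BuOH–THF, 0 °C to rt
Reagents that add atoms: none
Why: In this intramolecular aldol condensation C6 is the only enolisable carbon and the C5 ketone the only electrophile; the six-membered closure of ring B is helped by the fully substituted tether (gem-dialkyl effect) and made irreversible by E1cB loss of water, as in the Robinson annulation of 2,2,6-trimethylcyclohexanone, and the low temperature keeps an α-ketol shift from scrambling C8.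

Step 18
Reactants: 27 enone
Product: 28 the (E)-tosylhydrazone of 27
Conditions: TsNHNH2, EtOH–THF, 60 °C
Reagents that add atoms: 4-methylbenzenesulfonohydrazide, Cc1ccc(cc1)S(=O)(=O)NN
Why: Hydrazone condensation at the only remaining carbonyl group gives the conjugated tosylhydrazone, with the sulfonamide nitrogen turned away from quaternary C8.

Step 19
Reactants: 28 tosylhydrazone
Product: 30 16-(tert-butyldimethylsilyloxy)-9α,13-epoxy-5β-labd-6-en-14-yn-8α-ol, via allylic diazene 29 (not isolated)
Conditions: catecholborane, CHCl3, −10 °C; NaOAc·3H2O, reflux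
Reagents that add atoms: none
Why: In this alkene-transposing reduction of an enone tosylhydrazone, catecholborane should deliver hydride to C7 from the α face, opposite the C17 and C20 methyl groups; acetate-induced loss of sulfinate then gives the 7β-diazene, whose retro-ene loss of N2 hands its hydrogen suprafacially to the β face of C5, setting the cis ring fusion just as steroidal 4-en-3-ones give 5β-3-enes.

Step 20
Reactants: 30 tertiary allylic alcohol
Product: 31 the 8α-acetate of 30
Conditions: Ac2O, DMAP, Et3N, CH2Cl2, 40 °C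
Reagents that add atoms: acetic anhydride, CC(=O)OC(C)=O
Why: DMAP-catalysed acylation is carried out while O8 is the only free hydroxyl, so the tertiary acetate never has to be introduced in the presence of the more reactive 7-hydroxyl.

Step 21
Reactants: 31 olefinic acetate
Product: 32 8α-acetoxy-16-(tert-butyldimethylsilyloxy)-9α,13-epoxy-5β-labd-14-yne-6β,7β-diol
Conditions: OsO4 (5 mol %), NMO, acetone–H2O, rt
Reagents that add atoms: N-methylmorpholine N-oxide, C[N+]1([O-])CCOCC1; water, O
Why: Catalytic osmylation (syn dihydroxylation) takes the only alkene, terminal alkynes being much slower, and should approach the convex β face, anti to the allylic acetoxy group and away from ring A folded under the α face, which sets the 7β-hydroxyl.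

Step 22
Reactants: 32 diol
Product: 33 8α-acetoxy-7β-hydroxy-16-(tert-butyldimethylsilyloxy)-9α,13-epoxy-5β-labd-14-yn-6-one
Conditions: IBX (1.2 equiv), DMSO, rt
Reagents that add atoms: none
Why: IBX oxidises 1,2-diols to α-ketols without glycol cleavage, and it should engage the equatorial 6-hydroxyl first because the axial 7-hydroxyl is neopentylic, syn-axial to C11 and inductively deactivated by the neighbouring acetoxy carbon; the base-free medium leaves the 5β-hydrogen untouched.

Step 23
Reactants: 33 silyl ether
Product: 34 8α-acetoxy-7β,16-dihydroxy-9α,13-epoxy-5β-labd-14-yn-6-one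
Conditions: HF·pyridine, pyridine, THF, 0 °C
Reagents that add atoms: none
Why: Fluoride-induced desilylation in a buffered, weakly acidic medium frees O16 without generating basic alkoxides, which would invite acetyl migration, β-elimination of acetate or epimerisation at C5.

Step 24
Reactants: 34 homopropargylic alcohol
Product: 35 target CNP0275274.1: 8α-acetoxy-7β-hydroxy-9α,13;15,16-diepoxy-5β-labd-14-en-6-one (13S)
Conditions: [RhCl(cod)]2 (2.5 mol %), P(4-FC6H4)3 (cat.), DMF, 85 °C
Reagents that add atoms: none
Why: In this vinylidene-mediated cycloisomerisation of a homopropargylic alcohol (formal 5-endo-dig hydroalkoxylation), the terminal alkyne rearranges to a rhodium vinylidene, O16 adds to C15, and protodemetalation closes the 2,3-dihydrofuran ring D under neutral conditions, so the acid-labile enol ether is made last and C13 is untouched.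

Compound list
1 | 2,2,6-trimethylcyclohexanone (racemic) | CC1CCCC(C)(C)C1=O | starting material
2 | lithium 2,6,6-trimethylcyclohex-1-en-1-olate | [Li]OC1=C(C)CCCC1(C)C | intermediate
3 | allyl 2,6,6-trimethylcyclohex-1-en-1-yl carbonate | C=CCOC(=O)OC1=C(C)CCCC1(C)C | intermediate
4 | (R)-2-allyl-2,6,6-trimethylcyclohexanone | C=CC[C@@]1(C)CCCC(C)(C)C1=O | intermediate
5 | (R)-2,2,6-trimethyl-6-[(E)-prop-1-enyl]cyclohexanone | C/C=C/[C@@]1(C)CCCC(C)(C)C1=O | intermediate
6 | (R)-1,3,3-trimethyl-2-oxocyclohexane-1-carbaldehyde | O=C[C@@]1(C)CCCC(C)(C)C1=O | intermediate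
7 | furfuryl alcohol | OCc1ccco1 | starting material
8 | tert-butyl(furan-2-ylmethoxy)dimethylsilane | CC(C)(C)[Si](C)(C)OCc1ccco1 | intermediate
9 | 5-lithio derivative of 8 | [Li]c1ccc(CO[Si](C)(C)C(C)(C)C)o1 | intermediate
10 | furyl carbinol, 10R, C9 epimers (S drawn) | CC(C)(C)[Si](C)(C)OCc1ccc(o1)[C@@H](O)[C@@]2(C)CCCC(C)(C)C2=O | intermediate
11 | 6-hydroxypyranone (2S,6R epimer drawn) | O[C@]1(CO[Si](C)(C)C(C)(C)C)C=CC(=O)[C@@H](O1)[C@@]2(C)CCCC(C)(C)C2=O | intermediate
12 | 6-acetoxypyranone, key-step precursor (2S,6S epimer drawn) | CC(=O)O[C@]1(CO[Si](C)(C)C(C)(C)C)C=CC(=O)[C@@H](O1)[C@@]2(C)CCCC(C)(C)C2=O | intermediate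
13 | methyl acrylate | C=CC(=O)OC | starting material
14 | 6-(silyloxymethyl)-2-[(R)-1,3,3-trimethyl-2-oxocyclohexyl]-3-oxidopyrylium | [O-]c1ccc(CO[Si](C)(C)C(C)(C)C)[o+]c1[C@@]2(C)CCCC(C)(C)C2=O | intermediate
15 | cycloadduct, 8-oxabicyclo[3.2.1]oct-3-en-2-one (1S,5R,6S) | O=C1C=C[C@@]2(CO[Si](C)(C)C(C)(C)C)O[C@@]1(C[C@@H]2C(=O)OC)[C@@]3(C)CCCC(C)(C)C3=O | intermediate
16 | trimethylstannyl ester of 17 | O=C1C=C[C@@]2(CO[Si](C)(C)C(C)(C)C)O[C@@]1(C[C@@H]2C(=O)O[Sn](C)(C)C)[C@@]3(C)CCCC(C)(C)C3=O | intermediate
17 | C12 carboxylic acid | O=C1C=C[C@@]2(CO[Si](C)(C)C(C)(C)C)O[C@@]1(C[C@@H]2C(=O)O)[C@@]3(C)CCCC(C)(C)C3=O | intermediate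
18 | N-acyloxypyridine-2-thione (Barton ester) of 17 | O=C1C=C[C@@]2(CO[Si](C)(C)C(C)(C)C)O[C@@]1(C[C@@H]2C(=O)ON4C=CC=CC4=S)[C@@]3(C)CCCC(C)(C)C3=O | intermediate
19 | decarboxylated bicyclic enone (1S,5S) | O=C1C=C[C@@]2(CO[Si](C)(C)C(C)(C)C)O[C@@]1(CC2)[C@@]3(C)CCCC(C)(C)C3=O | intermediate
20 | 3-iodo enone (I on C7) | O=C1C(I)=C[C@@]2(CO[Si](C)(C)C(C)(C)C)O[C@@]1(CC2)[C@@]3(C)CCCC(C)(C)C3=O | intermediate
21 | 3-methyl enone (C6 on C7) | O=C1C(C)=C[C@@]2(CO[Si](C)(C)C(C)(C)C)O[C@@]1(CC2)[C@@]3(C)CCCC(C)(C)C3=O | intermediate
22 | tertiary allylic alcohol (1S,2R,5S) | C[C@@]1(O)C(C)=C[C@@]2(CO[Si](C)(C)C(C)(C)C)O[C@@]1(CC2)[C@@]3(C)CCCC(C)(C)C3=O | intermediate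
23 | open hydroxy keto aldehyde | CC(=O)[C@@](C)(O)[C@]1(CC[C@@](CO[Si](C)(C)C(C)(C)C)(C=O)O1)[C@@]2(C)CCCC(C)(C)C2=O | intermediate
24 | keto lactol (anomers at C14) | CC(=O)[C@@]1(C)OC(O)[C@]2(CO[Si](C)(C)C(C)(C)C)CC[C@]1(O2)[C@@]3(C)CCCC(C)(C)C3=O | intermediate
25 | alkynyl hydroxy diketone | CC(=O)[C@@](C)(O)[C@]1(CC[C@@](CO[Si](C)(C)C(C)(C)C)(C#C)O1)[C@@]2(C)CCCC(C)(C)C2=O | intermediate
26 | aldol ketol (5β,8α-dihydroxy-7-one, cis-fused) | O[C@]1(C)C(=O)C[C@]2(O)C(C)(C)CCC[C@]2(C)[C@@]13CC[C@@](CO[Si](C)(C)C(C)(C)C)(C#C)O3 | intermediate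
27 | 8α-hydroxy-16-TBSO-9α,13-epoxylabd-5-en-14-yn-7-one | O[C@]1(C)C(=O)C=C2C(C)(C)CCC[C@]2(C)[C@@]13CC[C@@](CO[Si](C)(C)C(C)(C)C)(C#C)O3 | intermediate
28 | (E)-tosylhydrazone of 27 | O[C@]1(C)/C(=N/NS(=O)(=O)c4ccc(C)cc4)C=C2C(C)(C)CCC[C@]2(C)[C@@]13CC[C@@](CO[Si](C)(C)C(C)(C)C)(C#C)O3 | intermediate
29 | 7β-diazenyl-5-ene (allylic diazene) | O[C@]1(C)[C@@H](N=N)C=C2C(C)(C)CCC[C@]2(C)[C@@]13CC[C@@](CO[Si](C)(C)C(C)(C)C)(C#C)O3 | intermediate
30 | 16-TBSO-9α,13-epoxy-5β-labd-6-en-14-yn-8α-ol | O[C@]1(C)C=C[C@@H]2C(C)(C)CCC[C@]2(C)[C@@]13CC[C@@](CO[Si](C)(C)C(C)(C)C)(C#C)O3 | intermediate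
31 | 8α-acetate of 30 | CC(=O)O[C@]1(C)C=C[C@@H]2C(C)(C)CCC[C@]2(C)[C@@]13CC[C@@](CO[Si](C)(C)C(C)(C)C)(C#C)O3 | intermediate
32 | 8α-acetoxy-6β,7β-diol | CC(=O)O[C@]1(C)[C@@H](O)[C@@H](O)[C@@H]2C(C)(C)CCC[C@]2(C)[C@@]13CC[C@@](CO[Si](C)(C)C(C)(C)C)(C#C)O3 | intermediate
33 | 8α-acetoxy-7β-hydroxy-6-ketone, 16-OTBS | CC(=O)O[C@]1(C)[C@@H](O)C(=O)[C@@H]2C(C)(C)CCC[C@]2(C)[C@@]13CC[C@@](CO[Si](C)(C)C(C)(C)C)(C#C)O3 | intermediate
34 | 8α-acetoxy-7β,16-dihydroxy-6-ketone | CC(=O)O[C@]1(C)[C@@H](O)C(=O)[C@@H]2C(C)(C)CCC[C@]2(C)[C@@]13CC[C@@](CO)(C#C)O3 | intermediate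
35 | CNP0275274.1 | CC(=O)O[C@]1(C)[C@@H](O)C(=O)[C@@H]2C(C)(C)CCC[C@]2(C)[C@@]12CC[C@@]1(C=COC1)O2 | target

Total steps: 24. Longest linear sequence: 23 (steps 1–4 and 6–24; step 5 is a one-step branch).

Steps most likely to fail

Step 9. The C10 centre may discriminate only weakly between the two faces of the ylide. Capture of the doubly substituted ylide may also be slow enough for dimerisation or decomposition to take over. The fallback replaces substrate control by reagent control. Starting again from 12, the ylide is released with Et3N in the presence of N-acryloyl-(2R)-bornane-10,2-sultam, or its enantiomer, whichever proves matched with C10. This is a more electron-poor acrylamide whose auxiliary shields one alkene face in dipolar cycloadditions without a Lewis acid. The product is the sultam cycloadduct F1. LiOH in aqueous THF then removes the auxiliary and gives acid 17, so step 10 is skipped and the route resumes at step 11.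

Step 19. Hydride may reach C7 from the β face instead of the α face. That would place the diazene on the α face and transfer hydrogen to the α face of C5, giving the trans ring fusion. The fallback turns this same bias to advantage. From 27, Luche reduction (NaBH4, CeCl3·7H2O, MeOH) from the β face gives the 7α-allylic alcohol F2. Selective formylation of the secondary hydroxyl (formic acetic anhydride, pyridine) then gives the 7α-formate F3. Pd(acac)2/PBu3 in THF ionises the formate with inversion, which puts palladium on the β face. After loss of CO2, the palladium hydride delivers hydrogen to the more substituted terminus C5 from that face (allylic formate hydrogenolysis). This returns the route to 30.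

Step 22. Oxidation may occur at the wrong carbinol or at both, and C5 may then be lost through enolisation of a diketone. The fallback avoids the diol altogether and keeps the original C7 oxygen. From 27, acetylation (Ac2O, DMAP) gives the 8α-acetoxy enone F4. Luche reduction from the α face gives the 7β-allylic alcohol F5. Dimethyldioxirane attacks the less hindered α face to give the 5α,6α-epoxide F6. BF3·OEt2 at −78 °C then opens the epoxide at tertiary C5, and the 6β-hydrogen migrates to the β face of C5 (Meinwald rearrangement, as in the conversion of steroidal 5α,6α-epoxides into 5β-6-ketones). This gives 33 directly and bypasses steps 18–22.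

Further compounds
F1 | step 9 | N-acyl (2R)-bornane-10,2-sultam analogue of cycloadduct 15 | O=C1C=C[C@@]2(CO[Si](C)(C)C(C)(C)C)O[C@@]1(C[C@@H]2C(=O)N4[C@@H]5C[C@H]6CC[C@]5(CS4(=O)=O)C6(C)C)[C@@]3(C)CCCC(C)(C)C3=O
F2 | step 19 | 16-TBSO-9α,13-epoxylabd-5-en-14-yne-7α,8α-diol | O[C@]1(C)[C@H](O)C=C2C(C)(C)CCC[C@]2(C)[C@@]13CC[C@@](CO[Si](C)(C)C(C)(C)C)(C#C)O3
F3 | step 19 | 7α-formate of F2 | O[C@]1(C)[C@H](OC=O)C=C2C(C)(C)CCC[C@]2(C)[C@@]13CC[C@@](CO[Si](C)(C)C(C)(C)C)(C#C)O3
F4 | step 22 | 8α-acetate of enone 27 | CC(=O)O[C@]1(C)C(=O)C=C2C(C)(C)CCC[C@]2(C)[C@@]13CC[C@@](CO[Si](C)(C)C(C)(C)C)(C#C)O3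
F5 | step 22 | 8α-acetoxy-7β-hydroxy-5-ene | CC(=O)O[C@]1(C)[C@@H](O)C=C2C(C)(C)CCC[C@]2(C)[C@@]13CC[C@@](CO[Si](C)(C)C(C)(C)C)(C#C)O3
F6 | step 22 | 8α-acetoxy-7β-hydroxy-5α,6α-epoxide | CC(=O)O[C@]1(C)[C@@H](O)[C@@H]4O[C@@]42C(C)(C)CCC[C@]2(C)[C@@]13CC[C@@](CO[Si](C)(C)C(C)(C)C)(C#C)O3
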